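The earlier runs and the new flask come from a simulation on assumed constants, and the scatter is random.

E, L and D grow out of X and Q, so the flask is read through how much X a charge of Q takes away.

| flask | X | Q | remark | time |
|---|---|---|---|---|
| Friday's | 0.45 M | 0.23 M | run made earlier |  |
| Saturday's | 0.45 M | 0.34 M | run made earlier |  |
| flask | 0.45 M | 0.450 M |  | 2.0 d |

- Friday's (time / h: X / %, E / %): 2.50: 86, 5; 5.00: 78, 6; 12.0: 66, 9; 30.0: 63, 12
- Saturday's (time / h: X / %, E / %): 4.00: 73, 5; 10.0: 56, 12; 20.0: 53, 14; 30.0: 52, 10

(readings scatter by 1.5 percentage points)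

- amount of X at 2.0 d, in percent of the X charged
- amount of E at 2.0 d, in percent of the X charged
- amount of L at 2.0 d, in percent of the X charged
- amount of D at 2.0 d, in percent of the X charged

- the numbers in the tables scatter with a standard deviation of 1.5 percentage points

Does X stop? Saturday's X drops by 1 point from 20.0 h to 30.0 h, against a scatter of 1.5 points, with 52% of X still there, which points to Q as the limiting reagent. The asked time is 1.60 times that last reading, so my reckoning takes the flask as stalled too.

How much X does more Q take? Friday's run has 0.511 equivalents of Q and has lost 37.0% of its X by its last reading. Saturday's has 0.756 and has lost 48.0% by its last reading. In logarithms, the equivalents rise by 0.170 decades and the share lost by 0.113. Their ratio is the take-up exponent 0.666, the slope of log share of X lost against log equivalents of Q. This reading carries the scatter of the runs; it is below one, so between these two runs the share of X lost grows more slowly than the charge of Q.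

Stretched beyond Saturday's run to the 1.00 equivalents of the asked flask, the exponent leaves 42.1% of X by my own reckoning. L and D stand in neither table, so this reckoning gives no figure for them.

The forecast gives X 42%, E 13%, L 6% and D 39%, reasoning “So L forms faster yet is consumed quickly, while E persists.”

The flask gives X 44.2%, E 15.1%, L 29.6% and D 7.41%.

    X + Q → E + Z (k = 4.27 × 10⁻⁵ L mol⁻¹ s⁻¹)
    X + Q → L + Z (k = 5.75 × 10⁻⁵ L mol⁻¹ s⁻¹)
    Q + E → D + Z (k = 6.52 × 10⁻⁵ L mol⁻¹ s⁻¹)
    Q + L → D + Z (k = 1.68 × 10⁻⁵ L mol⁻¹ s⁻¹)
    2 Q → G (k = 5.62 × 10⁻⁵ L mol⁻¹ s⁻¹)
    E ⇌ J (K = 0.240, k = 1.24 × 10⁻⁴ s⁻¹)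

X lies 2.1 points from the exponent's figure, while L stands 24 points above the forecast and D 32 points below it. Carried from Friday's run to the 0.409 equivalents of Q in the neighbour flask with 1.1 M of X, the exponent leaves 68.1% of X, and that flask holds 68.7% at the asked time. In the asked flask, L has a half-life of 1.1 d by its turning into D, longer than the 0.31 d of X by its turning into L, both at the concentrations as charged. At 1.00 d, Q is down to 2.88% of its charge, with L at 28.8%.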